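At early times, the first speaker reported, the two hands stand within the scatter of each other: Monday's run reads 48.1 % of left-handed substrate against 48.6 % of right-handed substrate at 2.50 h, so the meeting turned to the last readings.

the same everywhere: left-handed substrate 0.050 M; right-handed substrate 0.050 M
- Monday's: solid reagent 4 equiv; racemization catalyst 0.1 mol%; run made earlier
- Wednesday's: solid reagent 4 equiv; racemization catalyst 0.17 mol%; run made earlier
- flask: solid reagent 4.00 equiv; racemization catalyst 0.075 mol%; time 2.5 d

- Monday's (time / h: left-handed substrate / %, right-handed substrate / %): 2.50: 48.1, 48.6; 8.00: 48.0, 47.3; 15.0: 46.3, 48.5; 20.0: 44.4, 49.6; 30.0: 41.7, 45.8; 40.0: 35.4, 45.1; 50.0: 32.4, 40.7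
- Wednesday's (time / h: left-handed substrate / %, right-handed substrate / %): 4.00: 48.7, 49.4; 6.00: 49.6, 49.5; 8.00: 47.6, 49.6; 15.0: 45.9, 47.9; 20.0: 43.9, 47.4; 30.0: 40.7, 46.8; 50.0: 33.6, 40.5

(each reading ± 1 percentage point)

- partner is single-handed; left-handed substrate and right-handed substrate are mirror images of each other, charged as a racemate, each of them at the stated concentration
- solid, in amounts per volume of the solution: solid reagent
- at the start none of the solid reagent is in solution
- an excess is the difference of the two amounts in percent of their sum
- an excess is below zero if the other one leads
- the handed part of partner does not stay in what it makes, so the products of the two hands are mirror images too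

- part of the left-handed substrate and right-handed substrate charged together that has reacted at 2.5 d
- excess of left-handed product over right-handed product in the product at 2.5 d
- excess of right-handed substrate over left-handed substrate among what is left of the two at 2.5 d

The second speaker compared how far each hand had gone in Monday's run at 50.0 h. She divided the logarithm of the part of the left-handed substrate's own charge still there by the same logarithm for the right-handed substrate, and got 2.11. This is the apparent selectivity factor: the ratio of the two hands' rates, with the work of the racemization catalyst still mixed in. Wednesday's run at 50.0 h gave 1.89, less with more racemization catalyst.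

The third speaker warned that the gap between the two factors may be scatter, and it stands as a reading. Still, a straight line through both runs gives 2.19 for the new flask at 0.075 mol%. Read as a ratio of rates, that puts the product excess in this flask at 37.3 %, minuted as a low mark, since Wednesday's factor is less than Monday's.

The forecast gave 34 % reacted, 42 % in the product, above that mark, and 16 % among the substrates, adding “This selectivity is poorly determined”.

This flask gives 31.0 % reacted, a product excess of 53.1 % and a substrate excess of 16.3 %. At 2.50 d this flask holds 40.5 % of its catalyst as spent catalyst. Its leftovers, 58 % and 80 % of their own charges, give an apparent factor of 2.49, above the line's 2.19, and the product excess stands above the low mark.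

    partner + left-handed substrate → left-handed product (k = 0.655 M⁻¹ h⁻¹)
    partner + right-handed substrate → right-handed product (k = 0.170 M⁻¹ h⁻¹)
    left-handed substrate + racemization catalyst ⇌ right-handed substrate + racemization catalyst, rate k3*[racemization catalyst]*[left-handed substrate] forward; the back reaction follows from the equilibrium constant (k = 270 M⁻¹ h⁻¹)
    partner + racemization catalyst → spent catalyst (k = 0.547 M⁻¹ h⁻¹)
    solid reagent ⇌ partner, rate k5*(cs5 - [partner]) while solid is left; crystals form when [partner] > cs5 (solubility = 33.0 mM, k = 0.0504 h⁻¹)

For the neighbour flask with 0.19 mol% of racemization catalyst, the same line gives 1.82. Computed, that neighbour flask leaves 61 % of its left-handed substrate and 76 % of its right-handed substrate, an apparent factor of 1.80, with a substrate excess of 10.8 %.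

The earlier runs and the new flask stem from a simulated flask with constants of no real substance; scatter was added.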